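**Strategy.** Ring B (C5–C6–C7–C8–C9–C10, the ring with both hydroxyls) is closed last by forming C8–C9. Its 1,3-diol C6(OH)–C7H2–C8(OH)CH3 is an acetone aldol on a C6 aldehyde, and C8/C9 are two electrophilic carbons joined after polarity reversal: a SmI2-generated ketyl at C8 adds 6-exo to an (E)-vinyl sulfone on C10, setting C8 and C9 in one operation; the sulfone then carries the side chain and is removed. The precursor is a monocyclic ring-A fragment, cut from dehydroabietic acid with C4, C5 and C10 intact, bearing a β-hydroxy methyl ketone on C5 and the vinyl sulfone on C10.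

Key step: step 11

Remark: terpenoid numbering is used (ring A = C1–C5, C10; ring B = C5–C10; C17, C19, C20 = methyls on C8, C4, C10; C18 = formyl carbon; C11–C15 = chain from C9 to the lactone); the target is treated as the open hydroxy aldehyde drawn, and commercial ethyl 4-bromo-3-methylbut-2-enoate is assumed to be available as the E isomer.

Step 1
Reactants: 1 dehydroabietic acid
Product: 2 methyl dehydroabietate
Conditions: MeI, K2CO3, DMF, rt
Reagents that add atoms: iodomethane CI
Why: SN2 O-methylation of the hindered carboxylate, which is far easier than Fischer esterification at this neopentyl centre; no stereocentre is touched.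

Step 2
Reactants: 2 methyl dehydroabietate
Product: 3 methyl abieta-6,8,11,13-tetraen-18-oate
Conditions: DDQ (1.3 equiv), dry 1,4-dioxane, reflux
Reagents that add atoms: none
Why: Benzylic dehydrogenation: DDQ abstracts hydride from C7 and loss of H6 should give the styrene, further dehydrogenation being blocked by the quaternary C10.

Step 3
Reactants: 3 methyl abieta-6,8,11,13-tetraen-18-oate
Product: 4 6,7-seco diol
Conditions: O3, CH2Cl2/MeOH (4:1), −78 °C, until 3 is consumed; then NaBH4, −78 °C → rt
Reagents that add atoms: ozone [O-][O+]=O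
Why: Alkene ozonolysis with reductive work-up: the styrenic C6=C7 bond reacts far faster than the arene, and borohydride reduces both fragments to primary alcohols while the hindered C18 ester survives.

Step 4
Reactants: 4 6,7-seco diol
Product: 5 6,7-seco diacetate
Conditions: Ac2O, pyridine, DMAP (cat.), CH2Cl2, rt
Reagents that add atoms: acetic anhydride CC(=O)OC(C)=O
Why: Acylation protects both primary alcohols as esters, which are inert to the oxidant of step 5.

Step 5
Reactants: 5 6,7-seco diacetate
Product: 6 C10 carboxylic acid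
Conditions: RuCl3·xH2O (5 mol %), NaIO4 (excess), CCl4/MeCN/H2O (2:2:3), rt
Reagents that add atoms: sodium periodate [Na+].[O-]I(=O)(=O)=O; water O
Why: RuO4 formed in the flask degrades the electron-rich trialkylbenzene to the carboxylic acid on its tertiary alkyl substituent (arene-to-carboxyl degradation), so the former aromatic C9 remains on C10 as CO2H with C10 unchanged.

Step 6
Reactants: 6 C10 carboxylic acid
Product: 8 C9 aldehyde, via acid chloride 7 (not isolated)
Conditions: (COCl)2, DMF (cat.), CH2Cl2, 0 °C → rt; evaporate; LiAlH(Ot-Bu)3, THF, −78 °C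
Reagents that add atoms: oxalyl chloride ClC(=O)C(Cl)=O (chlorine of 7 only; nothing remains in 8)
Why: Acyl chloride reduction with the bulky alkoxyaluminium hydride at low temperature should stop at the aldehyde and leave the acetate and the methyl ester.

Step 7
Reactants: 8 C9 aldehyde
Product: 9 (E)-vinyl sulfone acetate
Conditions: (EtO)2P(O)CH2SO2Ph, LiHMDS, THF, −78 °C → rt
Reagents that add atoms: diethyl [(phenylsulfonyl)methyl]phosphonate CCOP(=O)(CS(=O)(=O)c1ccccc1)OCC
Why: Horner–Wadsworth–Emmons olefination of the neopentyl aldehyde; the sulfonyl-stabilised phosphonate anion should give the E alkene under thermodynamic control.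

Step 8
Reactants: 9 (E)-vinyl sulfone acetate
Product: 10 (E)-vinyl sulfone alcohol
Conditions: AcCl (0.3 equiv, gives HCl), MeOH, 0 °C → rt
Reagents that add atoms: none
Why: Acid-catalysed transesterification removes the primary acetate; the neopentyl C18 ester is too hindered to exchange, and under acid the free alcohol does not add to the vinyl sulfone.

Step 9
Reactants: 10 (E)-vinyl sulfone alcohol
Product: 11 C6 aldehyde
Conditions: Dess–Martin periodinane, NaHCO3, CH2Cl2, 0 °C
Reagents that add atoms: none
Why: Dess–Martin oxidation under buffered conditions gives the aldehyde without epimerising C5, which lies between two quaternary carbons.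

Step 10
Reactants: 11 C6 aldehyde
Product: 12 β-hydroxy methyl ketone
Conditions: (R)-proline (30 mol %), acetone/DMSO (1:4), rt
Reagents that add atoms: acetone CC(C)=O
Why: Proline-catalysed enamine aldol addition of acetone: the (R)-catalyst should deliver the enamine to one aldehyde face through its hydrogen-bonded chair transition state and set C6 as S, and the aldehyde cannot itself form an enamine because C5 is flanked by two quaternary carbons.

Step 11
Reactants: 12 β-hydroxy methyl ketone
Product: 13 bicyclic dihydroxy sulfone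
Conditions: SmI2 (2.5 equiv), THF/MeOH (4:1), −78 °C → 0 °C
Reagents that add atoms: none
Why: Single-electron transfer from divalent samarium to the ketone, assisted by chelation of the C6 hydroxyl, gives the C8 ketyl radical, which adds to C9 (the β-carbon of the vinyl sulfone); the α-sulfonyl radical is reduced to the carbanion and protonated by methanol. The closest known reaction type is the SmI2 ketyl–olefin reductive cyclization of ketones onto electron-poor alkenes. Ring B closes in the 6-exo-trig mode through a chair transition state fused to the ring-A chair, in which the C5 and C10 substituents are both equatorial. At C9 the sulfonyl-bearing alkene carbon lies pseudo-equatorial, so H9 should become axial (α), anti to the C10 methyl. At C8 the samarium-bound oxygen should stay pseudo-equatorial, chelated to the equatorial C6 oxygen and anti to the acceptor carbon, which places the methyl axial (8α-OH, 8β-CH3). The step needs cyclization to outrun plain reduction of the ketone or cleavage of the vinyl sulfone; chelation-accelerated ketyl formation, the absence of HMPA and the proximity of the activated acceptor should secure this.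

Step 12
Reactants: 13 bicyclic dihydroxy sulfone; 14 ethyl (E)-4-bromo-3-methylbut-2-enoate
Product: 15 C11-alkylated sulfone diester
Conditions: LDA (3.3 equiv), THF, −78 °C; then 14 (1.2 equiv), −78 °C; AcOH quench at −78 °C
Reagents that add atoms: none
Why: After the two alkoxides form, the sulfone-stabilised C11 carbanion is alkylated by the allylic bromide (SN2), attaching C12–C15 with the E trisubstituted alkene already in place; the new C11 centre is erased in step 14.

Step 13
Reactants: 15 C11-alkylated sulfone diester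
Product: 16 tetraol sulfone
Conditions: DIBAL-H (8 equiv), CH2Cl2, −78 °C → 0 °C; aq. Rochelle salt
Reagents that add atoms: none
Why: Hydride reduction converts the conjugated ethyl ester into the allylic alcohol (1,2-reduction) and the hindered C18 methyl ester into the primary alcohol; the sulfone is inert.

Step 14
Reactants: 16 tetraol sulfone
Product: 17 tetraol
Conditions: 6 % Na/Hg, Na2HPO4, MeOH/THF (3:1), −20 °C
Reagents that add atoms: none
Why: Reductive desulfonylation as in the Julia sequence: electron transfer cleaves the C11–S bond and the carbanion is protonated, with no conjugated ester left to be reduced.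

Step 15
Reactants: 17 tetraol
Product: 18 (E)-enal triol
Conditions: activated MnO2 (20 equiv), CH2Cl2, rt
Reagents that add atoms: none
Why: MnO2 oxidises only the allylic alcohol, leaving the saturated primary, secondary and tertiary hydroxyls.

Step 16
Reactants: 18 (E)-enal triol; 19 4-methylfuran-2(5H)-one
Product: 24 (Z)-ylidene butenolide triol, via silyloxyfuran 20 (not isolated), via trisilylated enal 21 (not isolated), via silylated aldol adduct 22 (not isolated), via silylated ylidene lactone 23 (not isolated)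
Conditions: 19 (3 equiv), TMSOTf (7 equiv), Et3N (8 equiv), CH2Cl2, 0 °C; add 18, −78 °C → −20 °C; DBU (5 equiv), rt; then 1 M HCl, THF, 0 °C
Reagents that add atoms: trimethylsilyl triflate C[Si](C)(C)OS(=O)(=O)C(F)(F)F (silicon of 20–23 only; nothing remains in 24)
Why: The silyl triflate and amine turn 19 into its 2-silyloxyfuran and cap the three hydroxyls, the furan adds through C5 to the activated enal carbonyl (vinylogous Mukaiyama aldol), DBU expels silanolate by E1cB elimination to give the ylidene lactone as the Z isomer (the E isomer would clash with the lactone methyl), and dilute acid cleaves the trimethylsilyl ethers.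

Step 17
Reactants: 24 (Z)-ylidene butenolide triol
Product: 25 target CNP0278517.1
Conditions: TEMPO (0.2 equiv), PhI(OAc)2 (1.1 equiv), CH2Cl2, rt
Reagents that add atoms: none
Why: TEMPO-catalysed oxidation: the oxoammonium salt should oxidise the primary C18 alcohol much faster than the hindered secondary C6 hydroxyl, giving the hydroxy aldehyde.

**Compound list**

1 | (+)-dehydroabietic acid, abieta-8,11,13-trien-18-oic acid (4α-CO2H, 4β-CH3, 5α-H, 10β-CH3) | CC(C)c1ccc2c(c1)CC[C@@H]3[C@]2(C)CCC[C@@]3(C)C(=O)O | starting material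
2 | methyl dehydroabietate (configuration as 1) | CC(C)c1ccc2c(c1)CC[C@@H]3[C@]2(C)CCC[C@@]3(C)C(=O)OC | intermediate
3 | methyl abieta-6,8,11,13-tetraen-18-oate (C6=C7; 5α-H, 10β-CH3) | CC(C)c1ccc2c(c1)C=C[C@@H]3[C@]2(C)CCC[C@@]3(C)C(=O)OC | intermediate
4 | methyl 6,7-dihydroxy-6,7-secoabieta-8,11,13-trien-18-oate (ring A: 4α-CO2CH3, 4β-CH3, 5α-H with 5β-CH2OH, 10β-CH3 with 10α-aryl) | OC[C@H]1[C@](C)(C(=O)OC)CCC[C@]1(C)c2ccc(C(C)C)cc2CO | intermediate
5 | 6,7-di-O-acetate of 4 | CC(=O)OC[C@H]1[C@](C)(C(=O)OC)CCC[C@]1(C)c2ccc(C(C)C)cc2COC(C)=O | intermediate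
6 | ring-A acid: cyclohexane with 4α-CO2CH3/4β-CH3, 5β-CH2OAc (5α-H), 10α-CO2H/10β-CH3 | CC(=O)OC[C@H]1[C@](C)(C(=O)OC)CCC[C@]1(C)C(=O)O | intermediate
7 | acid chloride of 6 | CC(=O)OC[C@H]1[C@](C)(C(=O)OC)CCC[C@]1(C)C(=O)Cl | intermediate (not isolated)
8 | C9 aldehyde: as 6 with 10α-CHO | CC(=O)OC[C@H]1[C@](C)(C(=O)OC)CCC[C@]1(C)C=O | intermediate
9 | (E)-vinyl sulfone acetate: as 6 with 10α-[(E)-2-(phenylsulfonyl)ethenyl] | CC(=O)OC[C@H]1[C@](C)(C(=O)OC)CCC[C@]1(C)/C=C/S(=O)(=O)c2ccccc2 | intermediate
10 | (E)-vinyl sulfone alcohol (5β-CH2OH) | OC[C@H]1[C@](C)(C(=O)OC)CCC[C@]1(C)/C=C/S(=O)(=O)c2ccccc2 | intermediate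
11 | C6 aldehyde (5β-CHO, 5α-H) | O=C[C@H]1[C@](C)(C(=O)OC)CCC[C@]1(C)/C=C/S(=O)(=O)c2ccccc2 | intermediate
12 | β-hydroxy methyl ketone: 5β-[(1S)-1-hydroxy-3-oxobutyl] on the ring of 11 | CC(=O)C[C@H](O)[C@H]1[C@](C)(C(=O)OC)CCC[C@]1(C)/C=C/S(=O)(=O)c2ccccc2 | intermediate
13 | trans-decalin sulfone: 4α-CO2CH3, 4β-CH3, 5α-H, 6α-OH, 8α-OH, 8β-CH3, 9α-H with 9β-CH2SO2Ph, 10β-CH3 | O=S(=O)(c1ccccc1)C[C@@H]2[C@@]3(C)CCC[C@@](C)(C(=O)OC)[C@@H]3[C@@H](O)C[C@@]2(C)O | intermediate
14 | ethyl (E)-4-bromo-3-methylbut-2-enoate | CCOC(=O)/C=C(\C)CBr | starting material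
15 | 13 alkylated at C11 with the (E)-CH2C(CH3)=CHCO2Et unit (C11 epimer mixture) | CCOC(=O)/C=C(\C)CC(S(=O)(=O)c1ccccc1)[C@@H]2[C@@]3(C)CCC[C@@](C)(C(=O)OC)[C@@H]3[C@@H](O)C[C@@]2(C)O | intermediate
16 | tetraol sulfone: C15 and C18 primary alcohols, 6α-OH, 8α-OH, C11 sulfone (13E) | OC/C=C(\C)CC(S(=O)(=O)c1ccccc1)[C@@H]2[C@@]3(C)CCC[C@@](C)(CO)[C@@H]3[C@@H](O)C[C@@]2(C)O | intermediate
17 | tetraol: (13E)-allylic alcohol chain on C9β, 4α-CH2OH, 6α-OH, 8α-OH | OC/C=C(\C)CC[C@@H]1[C@@]2(C)CCC[C@@](C)(CO)[C@@H]2[C@@H](O)C[C@@]1(C)O | intermediate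
18 | (13E)-enal triol | O=C/C=C(\C)CC[C@@H]1[C@@]2(C)CCC[C@@](C)(CO)[C@@H]2[C@@H](O)C[C@@]1(C)O | intermediate
19 | 4-methylfuran-2(5H)-one | CC1=CC(=O)OC1 | starting material
20 | 4-methyl-2-(trimethylsilyloxy)furan | Cc1coc(O[Si](C)(C)C)c1 | intermediate (not isolated)
21 | tris(trimethylsilyl) ether of 18 | O=C/C=C(\C)CC[C@@H]1[C@@]2(C)CCC[C@@](C)(CO[Si](C)(C)C)[C@@H]2[C@@H](O[Si](C)(C)C)C[C@@]1(C)O[Si](C)(C)C | intermediate (not isolated)
22 | silylated aldol adduct: butenolide C5 bonded to the C15 silyloxy carbon (mixture at the two new centres) | CC1=CC(=O)OC1C(O[Si](C)(C)C)/C=C(\C)CC[C@@H]2[C@@]3(C)CCC[C@@](C)(CO[Si](C)(C)C)[C@@H]3[C@@H](O[Si](C)(C)C)C[C@@]2(C)O[Si](C)(C)C | intermediate (not isolated)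
23 | tris(trimethylsilyl) ether of 24 | CC1=CC(=O)O/C1=C\C=C(/C)CC[C@@H]2[C@@]3(C)CCC[C@@](C)(CO[Si](C)(C)C)[C@@H]3[C@@H](O[Si](C)(C)C)C[C@@]2(C)O[Si](C)(C)C | intermediate (not isolated)
24 | (13E,15Z)-ylidene butenolide triol (4α-CH2OH, 6α-OH, 8α-OH) | CC1=CC(=O)O/C1=C\C=C(/C)CC[C@@H]2[C@@]3(C)CCC[C@@](C)(CO)[C@@H]3[C@@H](O)C[C@@]2(C)O | intermediate
25 | target CNP0278517.1 (4α-CHO, 6α-OH, 8α-OH, 13E, 15Z) | CC1=CC(=O)O/C1=C\C=C(/C)CC[C@@H]1[C@@]2(C)CCC[C@@](C)(C=O)[C@@H]2[C@@H](O)C[C@@]1(C)O | target

**Totals.** Total step count: 17. Longest linear sequence: 17 steps (1 → 25; 14 and 19 are commercial).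

**Steps most likely to fail**

Step 11 (key step). The ketyl may be reduced on to the 1,3-diol, or the vinyl sulfone may be cleaved, before C8–C9 forms; the ring may also close with the C8 oxygen axial. The fallback sets out from 8 and returns at 17. Wittig reaction of 8 with Ph3P=CHCH2SiMe3 should give the allylsilane acetate F1. K2CO3 in MeOH should give the allylsilane alcohol F2, and Dess–Martin oxidation the allylsilane aldehyde F3. The proline aldol of step 10 should then give the allylsilane hydroxy ketone F4. TiCl4 in CH2Cl2 at −78 °C should close ring B by intramolecular Hosomi–Sakurai allylation of the chelated ketone, giving the 9-vinyl diol F5. Hydroboration of the vinyl group with 9-BBN and B-alkyl Suzuki coupling with ethyl (E)-3-iodobut-2-enoate (PdCl2(dppf), K3PO4, DMF/H2O) should give the hydroxy diester F6, which DIBAL-H reduces to 17.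

Step 10. The aldehyde, shielded by two quaternary carbons, may react too slowly with the enamine or with poor facial selectivity. The fallback sets out from 11 and returns at 12. Reagent-controlled allylboration with (−)-Ipc2B(2-methylallyl) (Et2O, −78 °C; NaOH/H2O2 work-up) should give the homoallylic alcohol F7. Ozonolysis of its 1,1-disubstituted alkene (O3, CH2Cl2/MeOH, −78 °C; Me2S), to which the electron-poor vinyl sulfone is inert, should give 12.

Step 2. Hydride abstraction at the isopropyl methine or over-oxidation at C7 may compete with clean dehydrogenation. The fallback sets out from 2 and returns at 3. CrO3 in AcOH should give the 7-ketone F8; NaBH4 in MeOH should give the 7-alcohol F9; TsOH in toluene at reflux should dehydrate F9 to 3.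

**Further compounds**

F1 | step 11 | allylsilane acetate: 8 with 10α-CH=CHCH2SiMe3 in place of CHO (E/Z mixture) | CC(=O)OC[C@H]1[C@](C)(C(=O)OC)CCC[C@]1(C)C=CC[Si](C)(C)C
F2 | step 11 | allylsilane alcohol (5β-CH2OH) | OC[C@H]1[C@](C)(C(=O)OC)CCC[C@]1(C)C=CC[Si](C)(C)C
F3 | step 11 | allylsilane aldehyde (5β-CHO) | O=C[C@H]1[C@](C)(C(=O)OC)CCC[C@]1(C)C=CC[Si](C)(C)C
F4 | step 11 | allylsilane hydroxy ketone (6S) | CC(=O)C[C@H](O)[C@H]1[C@](C)(C(=O)OC)CCC[C@]1(C)C=CC[Si](C)(C)C
F5 | step 11 | 9-vinyl diol: trans-decalin with 9β-vinyl, 6α-OH, 8α-OH, 4α-CO2CH3 | C=C[C@@H]1[C@@]2(C)CCC[C@@](C)(C(=O)OC)[C@@H]2[C@@H](O)C[C@@]1(C)O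
F6 | step 11 | hydroxy diester: 15 without the sulfonyl group | CCOC(=O)/C=C(\C)CC[C@@H]1[C@@]2(C)CCC[C@@](C)(C(=O)OC)[C@@H]2[C@@H](O)C[C@@]1(C)O
F7 | step 10 | homoallylic alcohol: 5β-[(1S)-1-hydroxy-3-methylbut-3-enyl] on the ring of 11 | CC(=C)C[C@H](O)[C@H]1[C@](C)(C(=O)OC)CCC[C@]1(C)/C=C/S(=O)(=O)c2ccccc2
F8 | step 2 | methyl 7-oxoabieta-8,11,13-trien-18-oate | CC(C)c1ccc2c(c1)C(=O)C[C@@H]3[C@]2(C)CCC[C@@]3(C)C(=O)OC
F9 | step 2 | methyl 7-hydroxyabieta-8,11,13-trien-18-oate (C7 epimer mixture) | CC(C)c1ccc2c(c1)C(O)C[C@@H]3[C@]2(C)CCC[C@@]3(C)C(=O)OC
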